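The plan rests on cutting the upper C4–C4a bond. Ring A carbon C4a lies ortho to O1 and para to the C7 oxygen, so it is the built-in nucleophile. Ring D on C4 must end cis to the C3 hydroxyl of a 2,3-trans ring C. The precursor is a ring A aryl ether in which O1–C2 and ring B are in place, C3–C4 is a cis-oxirane and C4 carries the protected lower dihydroflavonol. Rear-side attack of C4a on benzylic C4 closes ring C, sets C4 by inversion and frees the C3 hydroxyl in one operation. Ring A is masked as a diphenylmethylene ketal, one step from pyrogallol.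

Key step: step 14

Remarks
- **Numbering.** The upper unit has rings A (benzo), C (pyran) and B (4-oxyphenyl). The lower unit has rings D (benzo), F (pyran) and E (4-oxyphenyl). Flavan numbering is used within each unit.
- **Configuration planned for, read from the target SMILES.** The upper unit is 2S,3R,4R (2,3-trans, 3,4-cis). The lower unit is 2R,3S,4R (2,3-trans, 3,4-trans).
- **Descriptor note.** Upper C4 is R in 20, S in 21 and R again in 22 and 23. Between 21 and 22 nothing happens at C4. Only the CIP ranking of C4a against C6 of ring D changes when O7 of ring D loses its benzyl group.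
- **Precursor design.** The C7/C8 oxygens of ring A are tied into a 2,2-diphenyl-1,3-dioxole instead of two benzyl ethers.
  - The free phenol comes in one step.
  - O7 stays coplanar with ring A and feeds C4a.
  - The surroundings of O1 are less crowded.
  - The ketal falls in the same hydrogenolysis as the benzyl ethers.
- **Assumption.** The (S,S) antipode of Ph-pybox is taken to give (R)-7. Both antipodes are commercial. The sense is checked by correlation on the first run, and the other antipode is used if needed.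

Step 1
Reactants: 1 pyrogallol
Product: 2 2,2-diphenyl-1,3-benzodioxol-4-ol
Conditions: Ph2CCl2, Ph2O, 175 °C
Reagents that add atoms: dichlorodiphenylmethane, ClC(Cl)(c1ccccc1)c1ccccc1
Why: Ketalisation of a catechol pair with a gem-dichloride, in which only two adjacent hydroxyls can close the five-membered dioxole, so exactly one phenol (the future O1) stays free.

Step 2
Reactants: 3 4-(benzyloxy)benzaldehyde; 4 ethynylmagnesium bromide
Product: 6 rac-1-[4-(benzyloxy)phenyl]prop-2-yn-1-yl acetate, via bromomagnesium alkoxide 5 (not isolated)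
Conditions: THF, 0 °C; then Ac2O, 0 °C to rt
Reagents that add atoms: acetic anhydride, CC(=O)OC(C)=O
Why: Grignard 1,2-addition to a non-enolisable aldehyde followed by O-acylation of the alkoxide in the same flask, the racemate being sufficient because the next step is stereoconvergent.

Step 3
Reactants: 2 2,2-diphenyl-1,3-benzodioxol-4-ol; 6 rac-1-[4-(benzyloxy)phenyl]prop-2-yn-1-yl acetate
Product: 7 (R)-4-({1-[4-(benzyloxy)phenyl]prop-2-yn-1-yl}oxy)-2,2-diphenyl-1,3-benzodioxole
Conditions: CuOTf·0.5C6H6 (5 mol %), (S,S)-Ph-pybox (10 mol %), iPr2NEt, ClCH2CH2Cl, −10 °C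
Reagents that add atoms: none
Why: Copper-catalysed asymmetric propargylic etherification, in which the copper acetylide of either enantiomer of 6 loses acetate to one planar copper allenylidene and the pybox pocket admits phenol 2 to a single face of the γ-carbon, which sets upper C2.

Step 4
Reactants: 8 2',3',4'-trihydroxyacetophenone
Product: 9 1-[3,4-bis(benzyloxy)-2-hydroxyphenyl]ethanone
Conditions: BnBr (2 equiv), K2CO3, acetone, reflux
Reagents that add atoms: benzyl bromide, BrCc1ccccc1
Why: Williamson etherification that stops after two benzylations because the 2'-hydroxyl is locked in a hydrogen bond to the ketone and is the least nucleophilic oxygen.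

Step 5
Reactants: 9 1-[3,4-bis(benzyloxy)-2-hydroxyphenyl]ethanone
Product: 10 1-[3,4-bis(benzyloxy)-2-hydroxy-5-iodophenyl]ethanone
Conditions: NIS, TFA (cat.), MeCN, rt, dark
Reagents that add atoms: N-iodosuccinimide, O=C1CCC(=O)N1I
Why: Electrophilic aromatic iodination directed to C5' (future C6 of ring D), the only open carbon that is para to the free phenol and ortho to the 4'-benzyloxy group, while C6' is flanked by the deactivating acyl group.

Step 6
Reactants: 10 1-[3,4-bis(benzyloxy)-2-hydroxy-5-iodophenyl]ethanone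
Product: 12 1-[3,4-bis(benzyloxy)-5-iodo-2-(methoxymethoxy)phenyl]ethanone, via sodium phenoxide 11 (not isolated)
Conditions: NaH, DMF, 0 °C; then MOMCl, 0 °C to rt
Reagents that add atoms: chloromethyl methyl ether, COCCl
Why: O-alkylation of the preformed phenoxide, a full equivalent of strong base being needed to break the chelate, and the acetal keeps the phenol from an Algar–Flynn–Oyamada-type cyclisation in the basic peroxide step.

Step 7
Reactants: 12 1-[3,4-bis(benzyloxy)-5-iodo-2-(methoxymethoxy)phenyl]ethanone; 3 4-(benzyloxy)benzaldehyde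
Product: 13 (E)-1-[3,4-bis(benzyloxy)-5-iodo-2-(methoxymethoxy)phenyl]-3-[4-(benzyloxy)phenyl]prop-2-en-1-one
Conditions: KOH, EtOH–THF, rt
Reagents that add atoms: none
Why: Claisen–Schmidt condensation of a methyl ketone with a non-enolisable aldehyde, the E1cB dehydration giving the E-chalcone.

Step 8
Reactants: 13 (E)-chalcone
Product: 14 [3,4-bis(benzyloxy)-5-iodo-2-(methoxymethoxy)phenyl]{(2R,3S)-3-[4-(benzyloxy)phenyl]oxiran-2-yl}methanone
Conditions: poly-L-leucine, urea·H2O2, DBU, THF, rt
Reagents that add atoms: urea–hydrogen peroxide, NC(N)=O.OO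
Why: Juliá–Colonna epoxidation, in which hydroperoxide adds to the chalcone bound at the helical terminus of poly-L-leucine and closes to the (αR,βS)-trans-epoxide, so that the α-carbon becomes lower C3 in its final configuration.

Step 9
Reactants: 14 (αR,βS)-chalcone epoxide
Product: 16 (2R,3R)-7,8-bis(benzyloxy)-2-[4-(benzyloxy)phenyl]-3-hydroxy-6-iodochroman-4-one, via free 2'-phenol epoxide 15 (not isolated)
Conditions: HCl, MeOH–THF, 45 °C
Reagents that add atoms: none
Why: Acidic acetal cleavage followed by 6-endo opening of the epoxide at the 4-alkoxybenzylic β-carbon by the liberated phenol, which leaves the C3–O bond untouched and sets C2 trans to C3, the diequatorial and thermodynamically preferred dihydroflavonol.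

Step 10
Reactants: 16 (2R,3R)-dihydroflavonol
Product: 17 (2R,3R)-3,7,8-tris(benzyloxy)-2-[4-(benzyloxy)phenyl]-6-iodochroman-4-one
Conditions: BnOC(=NH)CCl3, TfOH (cat.), CH2Cl2–cyclohexane, 0 °C to rt
Reagents that add atoms: benzyl 2,2,2-trichloroacetimidate, N=C(OCc1ccccc1)C(Cl)(Cl)Cl
Why: Acid-catalysed O-benzylation with a trichloroacetimidate, chosen because it needs no base and so cannot trigger retro-oxa-Michael opening of ring F or epimerisation at C2 and C3.

Step 11
Reactants: 7 (R)-propargylic aryl ether; 17 6-iodo dihydroflavonol tetrabenzyl ether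
Product: 18 (2R,3R)-3,7,8-tris(benzyloxy)-2-[4-(benzyloxy)phenyl]-6-{(3S)-3-[4-(benzyloxy)phenyl]-3-[(2,2-diphenyl-1,3-benzodioxol-4-yl)oxy]prop-1-yn-1-yl}chroman-4-one
Conditions: PdCl2(PPh3)2, CuI, Et3N, THF, rt, degassed
Reagents that add atoms: none
Why: Sonogashira coupling of an aryl iodide with a terminal alkyne at room temperature, where triethylamine is too weak to disturb ring F or the propargylic centre and any minor enantiomer of either fragment ends up as a separable diastereomer.

Step 12
Reactants: 18 diaryl-flanked alkyne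
Product: 19 (2R,3R)-3,7,8-tris(benzyloxy)-2-[4-(benzyloxy)phenyl]-6-{(1Z,3R)-3-[4-(benzyloxy)phenyl]-3-[(2,2-diphenyl-1,3-benzodioxol-4-yl)oxy]prop-1-en-1-yl}chroman-4-one
Conditions: H2 (1 atm), Pd/CaCO3 poisoned with Pb(OAc)2, quinoline, EtOAc, rt
Reagents that add atoms: none
Why: Lindlar semihydrogenation, whose syn delivery of hydrogen gives the Z-alkene while the poisoned surface leaves the benzyl ethers, the ketal and the ketone alone.

Step 13
Reactants: 19 Z-alkene
Product: 20 (2R,3R)-3,7,8-tris(benzyloxy)-2-[4-(benzyloxy)phenyl]-6-[(2R,3R)-3-{(S)-[4-(benzyloxy)phenyl][(2,2-diphenyl-1,3-benzodioxol-4-yl)oxy]methyl}oxiran-2-yl]chroman-4-one (upper 2S,3R,4R cis-oxirane)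
Conditions: (R,R)-(salen)MnCl [salen = N,N'-bis(3,5-di-tert-butylsalicylidene)cyclohexane-1,2-diamine dianion] (10 mol %), mCPBA, NMO, CH2Cl2, −78 °C
Reagents that add atoms: 3-chloroperoxybenzoic acid, OOC(=O)c1cccc(Cl)c1
Why: Jacobsen–Katsuki epoxidation of a cis-β-substituted styrene, in which the (R,R) catalyst makes the benzylic carbon R as it does with cis-β-methylstyrene, indene and cis-cinnamates, this face also being the one anti to the allylic C2–O1 bond in the A(1,3)-minimised conformer, so catalyst and substrate should reinforce each other in setting C3 and C4, and the low temperature restrains bond rotation in the radical intermediate.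

Step 14
Reactants: 20 cis-oxirane aryl ether
Product: 21 protected dimer: (2S,3R,4S)-2-[4-(benzyloxy)phenyl]-7,8-(diphenylmethylenedioxy)chroman-3-ol joined through C4 to C6 of (2R,3R)-3,7,8-tris(benzyloxy)-2-[4-(benzyloxy)phenyl]chroman-4-one (upper unit 2,3-trans-3,4-cis)
Conditions: (CF3)2CHOH–CH2Cl2 (4:1), 0.005 M, 0 °C to rt
Reagents that add atoms: none
Why: Hexafluoroisopropanol hydrogen-bonds to the oxirane oxygen and weakens the benzylic C4–O bond, C4a of ring A (ortho to O1, para to the ketal oxygen on C7) attacks C4 from the rear, and loss of the C4a proton from the arenium ion restores ring A and leaves the C3 hydroxyl. The closest known reaction type is the intramolecular Friedel–Crafts epoxy-arene cyclisation that turns 3-arylglycidyl aryl ethers into 4-arylchroman-3-ols with inversion at the benzylic carbon. Ring C closes in the 6-endo-tet mode, both oxirane carbons becoming ring members. C4 is the only new stereocentre and is controlled by the oxirane geometry: C2 and ring D are cis on the oxirane, so inversion at C4 puts ring D cis to the C3 hydroxyl, while the C2–O1 and C3–O bonds are untouched and keep the 2,3-trans relation. The step needs 6-endo over 5-exo regiochemistry, secured by benzylic activation of C4 through O7 (ortho) and O1 (para) of ring D against an unactivated C3, and it needs bond making to keep pace with bond breaking, which the lower C4 ketone favours because it draws on these same two oxygens and so restrains a free cation. The planar dioxole raises the donor strength of O7 of ring A towards C4a, the second activated site of ring A (C6) cannot reach C4, and the medium offers no competing nucleophile.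

Step 15
Reactants: 21 protected dimer
Product: 22 (2R,3R)-3,7,8-trihydroxy-2-(4-hydroxyphenyl)-6-[(2S,3R,4R)-3,7,8-trihydroxy-2-(4-hydroxyphenyl)chroman-4-yl]chroman-4-one
Conditions: H2 (1 atm), Pd(OH)2/C, THF–MeOH, rt
Reagents that add atoms: none
Why: Catalytic hydrogenolysis of five benzyl ethers and the diphenylmethylene ketal in one operation, run while lower C4 is still a ketone so that no benzylic C4 alcohol is ever exposed to palladium and hydrogen.

Step 16
Reactants: 22 free phenolic ketone
Product: 23 (2R,3S,4R)-2-(4-hydroxyphenyl)-6-[(2S,3R,4R)-3,7,8-trihydroxy-2-(4-hydroxyphenyl)chroman-4-yl]chromane-3,4,7,8-tetrol (target)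
Conditions: NaBH4 (excess), EtOH, 0 °C, under Ar
Reagents that add atoms: none
Why: Borohydride reduction of a 2,3-trans-dihydroflavonol, in which axial hydride delivery to C4 gives the equatorial 4-hydroxyl trans to the equatorial 3-hydroxyl (4R), the standard outcome for this substrate class, with near-neutral work-up under inert gas to spare the flavan-3,4-diol and the catechol rings.

Compound list
1 | pyrogallol | Oc1cccc(O)c1O | starting material
2 | 2,2-diphenyl-1,3-benzodioxol-4-ol | Oc1cccc2OC(c3ccccc3)(c3ccccc3)Oc12 | intermediate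
3 | 4-(benzyloxy)benzaldehyde | O=Cc1ccc(OCc2ccccc2)cc1 | starting material
4 | ethynylmagnesium bromide | C#C[Mg]Br | starting material
5 | bromomagnesium 1-[4-(benzyloxy)phenyl]prop-2-yn-1-olate (racemic) | C#CC(O[Mg]Br)c1ccc(OCc2ccccc2)cc1 | intermediate
6 | rac-1-[4-(benzyloxy)phenyl]prop-2-yn-1-yl acetate | C#CC(OC(C)=O)c1ccc(OCc2ccccc2)cc1 | intermediate
7 | (R)-4-({1-[4-(benzyloxy)phenyl]prop-2-yn-1-yl}oxy)-2,2-diphenyl-1,3-benzodioxole | c1ccc2OC(c3ccccc3)(c3ccccc3)Oc2c1O[C@@H](c1ccc(OCc3ccccc3)cc1)C#C | intermediate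
8 | 2',3',4'-trihydroxyacetophenone | CC(=O)c1ccc(O)c(O)c1O | starting material
9 | 1-[3,4-bis(benzyloxy)-2-hydroxyphenyl]ethanone | CC(=O)c1ccc(OCc2ccccc2)c(OCc2ccccc2)c1O | intermediate
10 | 1-[3,4-bis(benzyloxy)-2-hydroxy-5-iodophenyl]ethanone | CC(=O)c1cc(I)c(OCc2ccccc2)c(OCc2ccccc2)c1O | intermediate
11 | sodium 6-acetyl-2,3-bis(benzyloxy)-4-iodophenoxide | CC(=O)c1cc(I)c(OCc2ccccc2)c(OCc2ccccc2)c1[O-].[Na+] | intermediate
12 | 1-[3,4-bis(benzyloxy)-5-iodo-2-(methoxymethoxy)phenyl]ethanone | CC(=O)c1cc(I)c(OCc2ccccc2)c(OCc2ccccc2)c1OCOC | intermediate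
13 | (E)-1-[3,4-bis(benzyloxy)-5-iodo-2-(methoxymethoxy)phenyl]-3-[4-(benzyloxy)phenyl]prop-2-en-1-one | O=C(/C=C/c1ccc(OCc2ccccc2)cc1)c1cc(I)c(OCc2ccccc2)c(OCc2ccccc2)c1OCOC | intermediate
14 | [3,4-bis(benzyloxy)-5-iodo-2-(methoxymethoxy)phenyl]{(2R,3S)-3-[4-(benzyloxy)phenyl]oxiran-2-yl}methanone | O=C([C@@H]1O[C@H]1c1ccc(OCc2ccccc2)cc1)c1cc(I)c(OCc2ccccc2)c(OCc2ccccc2)c1OCOC | intermediate
15 | [3,4-bis(benzyloxy)-2-hydroxy-5-iodophenyl]{(2R,3S)-3-[4-(benzyloxy)phenyl]oxiran-2-yl}methanone | O=C([C@@H]1O[C@H]1c1ccc(OCc2ccccc2)cc1)c1cc(I)c(OCc2ccccc2)c(OCc2ccccc2)c1O | intermediate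
16 | (2R,3R)-7,8-bis(benzyloxy)-2-[4-(benzyloxy)phenyl]-3-hydroxy-6-iodochroman-4-one | Ic1cc2c(c(OCc3ccccc3)c1OCc1ccccc1)O[C@H](c1ccc(OCc3ccccc3)cc1)[C@@H](O)C2=O | intermediate
17 | (2R,3R)-3,7,8-tris(benzyloxy)-2-[4-(benzyloxy)phenyl]-6-iodochroman-4-one | Ic1cc2c(c(OCc3ccccc3)c1OCc1ccccc1)O[C@H](c1ccc(OCc3ccccc3)cc1)[C@@H](OCc1ccccc1)C2=O | intermediate
18 | alkyne joining upper C4 to C6 of ring D (upper C2 S; lower 2R,3R) | c1ccc2OC(c3ccccc3)(c3ccccc3)Oc2c1O[C@@H](c1ccc(OCc3ccccc3)cc1)C#Cc1cc2c(c(OCc3ccccc3)c1OCc1ccccc1)O[C@H](c1ccc(OCc3ccccc3)cc1)[C@@H](OCc1ccccc1)C2=O | intermediate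
19 | Z-alkene (upper C2 R; lower 2R,3R) | c1ccc2OC(c3ccccc3)(c3ccccc3)Oc2c1O[C@@H](c1ccc(OCc3ccccc3)cc1)/C=C\c1cc2c(c(OCc3ccccc3)c1OCc1ccccc1)O[C@H](c1ccc(OCc3ccccc3)cc1)[C@@H](OCc1ccccc1)C2=O | intermediate
20 | cis-oxirane aryl ether, precursor of the key step (upper 2S,3R,4R; lower 2R,3R) | c1ccc2OC(c3ccccc3)(c3ccccc3)Oc2c1O[C@@H](c1ccc(OCc3ccccc3)cc1)[C@@H]4O[C@@H]4c1cc2c(c(OCc3ccccc3)c1OCc1ccccc1)O[C@H](c1ccc(OCc3ccccc3)cc1)[C@@H](OCc1ccccc1)C2=O | intermediate
21 | protected dimer with free upper C3 hydroxyl and lower C4 ketone (upper 2S,3R,4S, 2,3-trans-3,4-cis; lower 2R,3R) | c1ccccc1COc1ccc([C@H]2Oc3c(cc([C@@H]4c5ccc6OC(c7ccccc7)(c7ccccc7)Oc6c5O[C@@H](c5ccc(OCc6ccccc6)cc5)[C@@H]4O)c(OCc4ccccc4)c3OCc3ccccc3)C(=O)[C@@H]2OCc2ccccc2)cc1 | intermediate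
22 | (2R,3R)-3,7,8-trihydroxy-2-(4-hydroxyphenyl)-6-[(2S,3R,4R)-3,7,8-trihydroxy-2-(4-hydroxyphenyl)chroman-4-yl]chroman-4-one | Oc1ccc([C@H]2Oc3c(cc([C@@H]4c5ccc(O)c(O)c5O[C@@H](c5ccc(O)cc5)[C@@H]4O)c(O)c3O)C(=O)[C@@H]2O)cc1 | intermediate
23 | (2R,3S,4R)-2-(4-hydroxyphenyl)-6-[(2S,3R,4R)-3,7,8-trihydroxy-2-(4-hydroxyphenyl)chroman-4-yl]chromane-3,4,7,8-tetrol | Oc1ccc([C@H]2Oc3c(cc([C@@H]4c5ccc(O)c(O)c5O[C@@H](c5ccc(O)cc5)[C@@H]4O)c(O)c3O)[C@@H](O)[C@@H]2O)cc1 | target

Total step count: 16.
Longest linear sequence: 13 steps (steps 4 to 16, from 8). The upper fragment (steps 1 to 3) joins at step 11.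

Steps most likely to fail

1. **Step 14.** The C4–O bond may ionise before C4a arrives, so that rotation about C3–C4 erodes the cis relation. Alternatively a hydride may migrate from C3 to C4 in a Meinwald-type rearrangement.

2. **Step 13.** Stepwise oxygen transfer through a benzylic radical may allow rotation and a leak towards the trans-oxirane. Turnover on the crowded alkene may be slow, and facial selectivity may be poor.
   - The fallback sets out from 19 and comes back at 20. It uses a concerted syn addition followed by a double inversion.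
   - OsO4/NMO attacks the Z-allylic ether anti to the C2–O1 bond in the conformer with C2–H eclipsing the alkene. This is the empirical rule for osmylation of allylic ethers, and it gives the acyclic 3,4-diol F1.
   - MeC(OMe)3/PPTS converts F1 into the cyclic orthoacetate F2.
   - Acetyl bromide opens the derived acetoxonium ion at benzylic C4 with inversion to the 3-acetoxy-4-bromide F3.
   - K2CO3/MeOH at 0 °C frees the C3 alkoxide, which displaces bromide with a second inversion and closes the cis-oxirane 20.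

3. **Step 3.** The electron-rich phenol may attack the allenylidene through carbon instead of oxygen. Uncatalysed ionisation of the 4-alkoxybenzylic acetate may erode the enantioselectivity.
   - The fallback sets out from 3 and comes back at 7. It sets the centre at the alcohol stage.
   - Trimethylsilylacetylene is added to 3 with Et2Zn, Ti(OiPr)4 and the BINOL antipode that furnishes the (R)-propargylic alcohol F4.
   - A Mitsunobu reaction with phenol 2 (PPh3, DIAD, toluene, −20 °C) forms the C2–O1 bond with inversion and gives the silylated aryl ether F5.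
   - K2CO3/MeOH removes the silyl group to give 7.

Further compounds
F1 | step 13 | acyclic 3,4-diol from syn-dihydroxylation of the Z-alkene (O1 and O3 erythro) | c1ccc2OC(c3ccccc3)(c3ccccc3)Oc2c1O[C@@H](c1ccc(OCc3ccccc3)cc1)[C@H](O)[C@H](O)c1cc2c(c(OCc3ccccc3)c1OCc1ccccc1)O[C@H](c1ccc(OCc3ccccc3)cc1)[C@@H](OCc1ccccc1)C2=O
F2 | step 13 | cyclic orthoacetate of F1 (orthoester carbon unassigned) | c1ccc2OC(c3ccccc3)(c3ccccc3)Oc2c1O[C@@H](c1ccc(OCc3ccccc3)cc1)[C@@H]4OC(C)(OC)O[C@@H]4c1cc2c(c(OCc3ccccc3)c1OCc1ccccc1)O[C@H](c1ccc(OCc3ccccc3)cc1)[C@@H](OCc1ccccc1)C2=O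
F3 | step 13 | 3-acetoxy-4-bromide (C4 inverted relative to F1) | c1ccc2OC(c3ccccc3)(c3ccccc3)Oc2c1O[C@@H](c1ccc(OCc3ccccc3)cc1)[C@H](OC(C)=O)[C@@H](Br)c1cc2c(c(OCc3ccccc3)c1OCc1ccccc1)O[C@H](c1ccc(OCc3ccccc3)cc1)[C@@H](OCc1ccccc1)C2=O
F4 | step 3 | (R)-1-[4-(benzyloxy)phenyl]-3-(trimethylsilyl)prop-2-yn-1-ol | O[C@H](c1ccc(OCc2ccccc2)cc1)C#C[Si](C)(C)C
F5 | step 3 | (S)-4-({1-[4-(benzyloxy)phenyl]-3-(trimethylsilyl)prop-2-yn-1-yl}oxy)-2,2-diphenyl-1,3-benzodioxole | c1ccc2OC(c3ccccc3)(c3ccccc3)Oc2c1O[C@@H](c1ccc(OCc3ccccc3)cc1)C#C[Si](C)(C)C
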